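**Plan**
- Cuts: (i) the diarylmethane bond between the phloroglucinol core and the dihydrobenzofuran (made as core–CHO plus aryl-lithium). (ii) In each furo[2,3-b]chromene unit (O1, C2, C3, C3a, C4 … O9, C9a) the aryl–C4 bond and the aryl O9–C9a ketal bond, back to 2,4,6-trihydroxybenzaldehyde and two equivalents of one dihydrofuranylmethanol. (iii) In each tetrahydrofuran ring the O1–C2 bond, back to a cyclopropane.
- Enabling feature: in each tetrahydrofuran ring, O1 and the methyl ketal carbon C9a sit next to C3a. Read as the enol ether O1–C9a(CH3)=C3a, these are the C=O of an acetyl group on a cyclopropane made of C3a, C3 and C2. The benzylic carbon C4, carried as an ester, is the second acceptor on C3a that makes the three-membered ring electrophilic.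
- Forward order: cyclopropane (step 1), C-acetylation (2), five-membered ring by a two-atom ring expansion (3), reduction (4), both pyran rings and both ketals in one double annulation (5), carbonate (6), dihydrobenzofuran (7), fragment union through an ortho-quinone methide (8).
- Stereochemistry: both C3 methyl centres come from (R)-propylene oxide (inversion in step 1); the acyl-bearing cyclopropane carbon is an epimer mixture that converges in step 3; C3a and C9a follow from substrate control in step 5; the dihydrobenzofuran C2 (S) is set by a chiral Pd catalyst.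

Key step: step 3

Remark: the configurations read from the structure are S at C2 of the dihydrobenzofuran and (3R,3aR,9aR) for each ketal unit; compounds 1, 2, 4, 10, 14, 15 and the chiral ligand are taken as purchasable.

**Step 1**
Reactants: 1 (R)-2-methyloxirane; 2 tert-butyl 2-(diethoxyphosphoryl)acetate
Product: 3 tert-butyl (1S,2S)-2-methylcyclopropane-1-carboxylate
Conditions: NaH, DME, 0 °C to rt; then 1, sealed vessel, 120 °C
Reagents that add atoms: none
Why: Wadsworth–Emmons cyclopropanation, in which the phosphonate carbanion opens the epoxide at CH2, the phosphoryl group moves to the alkoxide and the ester enolate displaces phosphate at the methyl-bearing carbon by 3-exo-tet SN2 with inversion, so the (R)-epoxide should give the (2S) centre and the trans ester.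

**Step 2**
Reactants: 3 tert-butyl (1S,2S)-2-methylcyclopropane-1-carboxylate; 4 acetyl chloride
Product: 6 tert-butyl (2S)-1-acetyl-2-methylcyclopropane-1-carboxylate (both C1 epimers), via lithium enolate 5 (not isolated)
Conditions: LDA, THF, −78 °C; enolate added to AcCl (2 equiv), THF, −78 °C
Reagents that add atoms: none
Why: Claisen-type C-acylation of a fully substituted lithium ester enolate (the tert-butyl ester suppresses self-condensation, inverse addition avoids proton transfer to the product); the new quaternary C1 forms as both epimers, which does not matter because step 3 erases this centre.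

**Step 3**
Reactants: 6 tert-butyl (2S)-1-acetyl-2-methylcyclopropane-1-carboxylate (both C1 epimers)
Product: 8 tert-butyl (4R)-2,4-dimethyl-4,5-dihydrofuran-3-carboxylate, via ammonium enolate 7 (not isolated)
Conditions: DABCO (20 mol %), DMSO, 120 °C
Reagents that add atoms: none
Why: DABCO should add in an SN2 homoconjugate fashion to the unsubstituted ring CH2 (C3) of the doubly activated cyclopropane, the C1–C3 bond opens to the stabilised keto-ester enolate 7, and the ketone enolate oxygen then displaces the ammonium group at the same CH2, so that C=O is inserted into the C1–C3 bond (three-membered carbocycle to five-membered enol ether, two atoms more). The closest known reaction type is the amine- or halide-catalysed Cloke–Wilson rearrangement of 1-acylcyclopropane-1-carboxylates to 4,5-dihydrofuran-3-carboxylates. The dihydrofuran ring closes by 5-exo-tet O-alkylation. No new stereocentre is made: the methyl-bearing carbon is not touched and keeps its configuration (2S becomes 4R only through a change of CIP ranks), while C1 becomes sp2, so both C1 epimers of 6 converge on one product. The step needs attack at CH2 and not at CH(CH3), and O-closure by the ketone and not the ester oxygen; the first is secured by the steric bias of a bulky amine in an SN2 transition state and by the absence of acid, which would favour cleavage toward the secondary carbon, the second by the higher nucleophilicity of the ketone enolate oxygen and by the fact that C-closure only regenerates 6 whereas O-closure gives the conjugated vinylogous carbonate with loss of ring strain.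

**Step 4**
Reactants: 8 tert-butyl (4R)-2,4-dimethyl-4,5-dihydrofuran-3-carboxylate
Product: 9 [(4R)-2,4-dimethyl-4,5-dihydrofuran-3-yl]methanol
Conditions: LiAlH4, Et2O, 0 °C to rt; basic work-up, used crude
Reagents that add atoms: none
Why: Hydride 1,2-reduction of the vinylogous carbonate ester to the allylic alcohol, which leaves C4 untouched; the acid-labile product is carried on at once.

**Step 5**
Reactants: 9 [(4R)-2,4-dimethyl-4,5-dihydrofuran-3-yl]methanol (2.3 equiv); 10 2,4,6-trihydroxybenzaldehyde
Product: 12 bis-ketal aldehyde (2-hydroxybenzaldehyde with two cis-fused (3R,3aR,9aR)-3,9a-dimethyl-tetrahydrofuro[2,3-b]pyran units annulated at ring C3–C4 and C5–C6; benzylic CH2 on ring C3 and C5; ketal oxygen on ring C4 and C6), via mono-ketal aldehyde 11 (not isolated)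
Conditions: BF3·OEt2, MgSO4, Et2O, 0 °C
Reagents that add atoms: none
Why: Lewis-acid Friedel–Crafts/ketalisation cascade (formal (3+3) annulation of a phenol with a 3-(hydroxymethyl)dihydrofuran through its 2-methyl-3-methylene oxocarbenium ion) at the two ring positions flanked by oxygens; cis ring fusion is enforced by the bicyclic ketal, the benzylic CH2 should settle trans to the C3 methyl (methyl on the convex face) under reversible protonation and ketalisation, and the ortho hydroxyl hydrogen-bonded to the formyl group is the one expected to stay free.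

**Step 6**
Reactants: 12 bis-ketal aldehyde
Product: 13 tert-butyl carbonate of 12 (O-Boc on the phenol ortho to the formyl group)
Conditions: Boc2O, i-Pr2NEt, DMAP (cat.), THF, 0 °C to rt
Reagents that add atoms: di-tert-butyl dicarbonate, CC(C)(C)OC(=O)OC(=O)OC(C)(C)C
Why: DMAP-catalysed O-acylation of the only free phenol; no stereocentre is touched and the ketals are stable to the basic conditions.

**Step 7**
Reactants: 14 4-bromo-2-iodophenol; 15 isoprene (excess)
Product: 16 (S)-5-bromo-2-(prop-1-en-2-yl)-2,3-dihydro-1-benzofuran
Conditions: Pd2(dba)3 (2.5 mol %), chiral sulfinamide–phosphine ligand (Sadphos type, enantiomer chosen for S), K2CO3, toluene, 60 °C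
Reagents that add atoms: none
Why: Enantioselective Heck/Tsuji–Trost heteroannulation of a 1,3-diene (asymmetric Larock-type annulation): oxidative addition at C–I only, carbopalladation at the unsubstituted vinyl terminus of isoprene, then phenoxide attack on the π-allyl at its internal terminus closes the five-membered ring, with the ligand setting C2.

**Step 8**
Reactants: 16 (S)-5-bromo-2-(prop-1-en-2-yl)-2,3-dihydro-1-benzofuran; 13 tert-butyl carbonate of 12
Product: 20 target CNP0131395.1, via aryllithium 17 (not isolated), via lithium alkoxide 18 (not isolated), via ortho-quinone methide 19 (not isolated)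
Conditions: 16, n-BuLi, THF, −78 °C; add 13, −78 °C; then NaBH4, THF/H2O, 0 °C to rt; pH 7 work-up
Reagents that add atoms: none
Why: Aryllithium 1,2-addition to the aldehyde, carbonate migration to the benzylic oxygen and β-elimination should give the ortho-quinone methide, which borohydride reduces by 1,4-hydride addition to the diarylmethane phenol (reductive ortho-quinone methide coupling of an O-Boc salicylaldehyde); the transient carbinol centre is destroyed and no other stereocentre is affected.

**Compound list**
1 | (R)-2-methyloxirane | C[C@@H]1CO1 | starting material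
2 | tert-butyl 2-(diethoxyphosphoryl)acetate | CCOP(=O)(OCC)CC(=O)OC(C)(C)C | starting material
3 | tert-butyl (1S,2S)-2-methylcyclopropane-1-carboxylate | C[C@H]1C[C@@H]1C(=O)OC(C)(C)C | intermediate
4 | acetyl chloride | CC(=O)Cl | starting material
5 | lithium enolate of 3 (not isolated) | [Li+].C[C@H]1CC1=C([O-])OC(C)(C)C | intermediate
6 | tert-butyl (2S)-1-acetyl-2-methylcyclopropane-1-carboxylate, both C1 epimers | C[C@H]1CC1(C(C)=O)C(=O)OC(C)(C)C | intermediate
7 | ammonium enolate from DABCO attack at the ring CH2 of 6 (not isolated) | CC([O-])=C(C(=O)OC(C)(C)C)[C@@H](C)C[N+]12CCN(CC1)CC2 | intermediate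
8 | tert-butyl (4R)-2,4-dimethyl-4,5-dihydrofuran-3-carboxylate | CC1=C(C(=O)OC(C)(C)C)[C@@H](C)CO1 | intermediate
9 | [(4R)-2,4-dimethyl-4,5-dihydrofuran-3-yl]methanol | CC1=C(CO)[C@@H](C)CO1 | intermediate
10 | 2,4,6-trihydroxybenzaldehyde | O=Cc1c(O)cc(O)cc1O | starting material
11 | mono-ketal aldehyde: 2,6-dihydroxybenzaldehyde with one (3R,3aR,9aR) unit at ring C3 (CH2) and C4 (O) (not isolated) | O=Cc1c(O)c2c(cc1O)O[C@@]3(C)OC[C@H](C)[C@H]3C2 | intermediate
12 | bis-ketal aldehyde: 2-hydroxybenzaldehyde with (3R,3aR,9aR) units at ring C3/C4 and C5/C6 | O=Cc1c(O)c2c(c3c1O[C@@]4(C)OC[C@H](C)[C@H]4C3)O[C@@]5(C)OC[C@H](C)[C@H]5C2 | intermediate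
13 | tert-butyl carbonate of 12 | O=Cc1c(OC(=O)OC(C)(C)C)c2c(c3c1O[C@@]4(C)OC[C@H](C)[C@H]4C3)O[C@@]5(C)OC[C@H](C)[C@H]5C2 | intermediate
14 | 4-bromo-2-iodophenol | Oc1ccc(Br)cc1I | starting material
15 | isoprene | C=CC(C)=C | starting material
16 | (S)-5-bromo-2-(prop-1-en-2-yl)-2,3-dihydro-1-benzofuran | C=C(C)[C@@H]1Cc2cc(Br)ccc2O1 | intermediate
17 | [(S)-2-(prop-1-en-2-yl)-2,3-dihydro-1-benzofuran-5-yl]lithium (not isolated) | C=C(C)[C@@H]1Cc2cc([Li])ccc2O1 | intermediate
18 | lithium alkoxide from addition of 17 to 13, carbinol centre undefined (not isolated) | [Li+].C=C(C)[C@@H]1Cc2cc(C([O-])c3c(OC(=O)OC(C)(C)C)c4c(c5c3O[C@@]6(C)OC[C@H](C)[C@H]6C5)O[C@@]7(C)OC[C@H](C)[C@H]7C4)ccc2O1 | intermediate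
19 | ortho-quinone methide, exocyclic C=C geometry undefined (not isolated) | C=C(C)[C@@H]1Cc2cc(C=C3C(=O)C4=C(C5=C3O[C@@]6(C)OC[C@H](C)[C@H]6C5)O[C@@]7(C)OC[C@H](C)[C@H]7C4)ccc2O1 | intermediate
20 | CNP0131395.1: phenol core with two (3R,3aR,9aR) ketal units and the [(S)-2-isopropenyl-2,3-dihydrobenzofuran-5-yl]methyl group | C=C(C)[C@@H]1Cc2cc(Cc3c(O)c4c(c5c3O[C@@]6(C)OC[C@H](C)[C@H]6C5)O[C@@]7(C)OC[C@H](C)[C@H]7C4)ccc2O1 | target

**Count**
Total steps: 8. Longest linear sequence: 7 (steps 1–6 and 8).

**Steps most likely to fail**

Step 3. The amine may open the ring at the methyl-bearing carbon (leading to the 2,5-dimethyl regioisomer), or turnover may be slow with reversion to the cyclopropane. The fallback gives up the ring expansion and sets out from acetyl chloride 4, which C-acylates the lithium enolate (LDA, THF, −78 °C) of purchased (R)-4-methyldihydrofuran-2(3H)-one to give (4R)-3-acetyl-4-methyldihydrofuran-2(3H)-one F1. Acid methanolysis with cyclodehydration (HCl, MeOH, reflux) should give methyl (4R)-2,4-dimethyl-4,5-dihydrofuran-3-carboxylate F2, and LiAlH4 reduction comes back to the route at 9.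

Step 5. The formyl group may condense with electron-rich ring positions under the Lewis acid, in competition with the annulation. The fallback sets out from 9 and uses purchased methyl 2,4,6-trihydroxybenzoate in place of 10 under the same annulation conditions, giving the bis-ketal methyl ester F3. Reduction (LiAlH4, THF, 0 °C) gives the bis-ketal salicyl alcohol F4, and MnO2 oxidation (CH2Cl2, rt) comes back to the route at 12.

Step 7. Enantiofacial control in the C–O bond-forming allylic substitution may be insufficient, or oxidative addition at C–Br may compete. The fallback sets out from 14 and comes back at 16: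
- Stille coupling at C–I with tributyl(3-methylbut-2-en-1-yl)stannane (Pd(PPh3)4, DMF, 80 °C) gives 4-bromo-2-(3-methylbut-2-en-1-yl)phenol F5.
- Acetylation (Ac2O, pyridine) gives 4-bromo-2-(3-methylbut-2-en-1-yl)phenyl acetate F6.
- Shi epoxidation (fructose-derived ketone of the enantiomeric series that delivers the R epoxide, Oxone, K2CO3, MeCN/buffer, 0 °C) gives the (R)-epoxide acetate F7.
- K2CO3 in MeOH removes the acetate, and the phenoxide opens the epoxide 5-exo with inversion to give (S)-2-(5-bromo-2,3-dihydro-1-benzofuran-2-yl)propan-2-ol F8.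
- Dehydration with Burgess reagent (toluene, 70 °C) gives 16.

**Further compounds**
F1 | step 3 | (4R)-3-acetyl-4-methyldihydrofuran-2(3H)-one (C3 epimers) | CC(=O)C1[C@@H](C)COC1=O
F2 | step 3 | methyl (4R)-2,4-dimethyl-4,5-dihydrofuran-3-carboxylate | CC1=C(C(=O)OC)[C@@H](C)CO1
F3 | step 5 | methyl ester analogue of 12 (CO2CH3 in place of CHO) | COC(=O)c1c(O)c2c(c3c1O[C@@]4(C)OC[C@H](C)[C@H]4C3)O[C@@]5(C)OC[C@H](C)[C@H]5C2
F4 | step 5 | salicyl alcohol analogue of 12 (CH2OH in place of CHO) | OCc1c(O)c2c(c3c1O[C@@]4(C)OC[C@H](C)[C@H]4C3)O[C@@]5(C)OC[C@H](C)[C@H]5C2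
F5 | step 7 | 4-bromo-2-(3-methylbut-2-en-1-yl)phenol | Oc1ccc(Br)cc1CC=C(C)C
F6 | step 7 | 4-bromo-2-(3-methylbut-2-en-1-yl)phenyl acetate | CC(=O)Oc1ccc(Br)cc1CC=C(C)C
F7 | step 7 | 4-bromo-2-{[(2R)-3,3-dimethyloxiran-2-yl]methyl}phenyl acetate | CC(=O)Oc1ccc(Br)cc1C[C@H]1OC1(C)C
F8 | step 7 | (S)-2-(5-bromo-2,3-dihydro-1-benzofuran-2-yl)propan-2-ol | CC(C)(O)[C@@H]1Cc2cc(Br)ccc2O1
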